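The α-methylene-γ-butyrolactone is disconnected into carbon dioxide and an ethynyl epoxide. In one operation, nickel-catalysed electroreductive Markovnikov hydrocarboxylation of the C7 ethynyl group forges the C11–C12 bond (α-carbon to carbonyl), and the magnesium acrylate so formed opens the strained C8–C9 oxirane at C8 (5-exo, anti), forging O–C8. The step exploits the cis C7/C8 fusion of the lactone on the cyclohexane and the trans C8–O/C9–O pattern: one oxirane, cis to the C6 oxygen, fixes both centres, since C8 is inverted and C9 keeps its oxygen as the only free hydroxyl. The precursor, a 7-ethynyl-8,9-epoxycyclohexane bearing the C6 angelate, is built from benzoquinone monoketal by two conjugate additions.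

Key step: step 14

Remarks on the chemistry:
- Locants follow elemanolide numbering. C10 is the quaternary ring carbon (methyl, vinyl), C5 carries the three-carbon side chain (C4, C3 = CH2, C15 = CHO), C6 carries the angelate, C7 and C8 are the lactone fusion carbons, and C9 carries the 2-methylbutanoate. C11, C12 and C13 are the lactone α-carbon, carbonyl carbon and exocyclic CH2.
- "Up" is the ring face of the C10 vinyl group and "down" that of the C10 methyl group.
- The sense of induction in step 2 is assigned by analogy with 2-cyclohexenone; the enantiomeric ligand would be used if the opposite sense were found.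

Step 1
Reactants: 1 4-methoxybenzyl propargyl ether
Product: 2 2-[3-(4-methoxybenzyloxy)prop-1-en-2-yl]-4,4,5,5-tetramethyl-1,3,2-dioxaborolane
Conditions: CuCl (5 mol %), 1,3-dimesitylimidazolinium chloride (5 mol %), NaOt-Bu (20 mol %), B2pin2 (1.1 equiv), MeOH (2 equiv), THF, −50 → −15 °C
Reagents that add atoms: bis(pinacolato)diboron, CC1(C)OB(OC1(C)C)B1OC(C)(C)C(C)(C)O1
Why: Copper-catalysed protoboration of a terminal alkyne (carbene–copper boryl addition, then protonation by methanol), in which the N-aryl carbene ligand and the propargylic ether oxygen should direct boron to the internal carbon (Markovnikov) and give the 1,1-disubstituted alkenylboronate.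

Step 2
Reactants: 2 alkenylboronate; 3 4,4-dimethoxycyclohexa-2,5-dien-1-one (1.5 equiv)
Product: 4 (R)-4,4-dimethoxy-5-[3-(4-methoxybenzyloxy)prop-1-en-2-yl]cyclohex-2-en-1-one
Conditions: [Rh(cod)Cl]2 (2.5 mol %), (R)-BINAP (6 mol %), KOH (0.3 equiv), dioxane/H2O (10:1), 40 °C
Reagents that add atoms: none
Why: Hayashi–Miyaura rhodium-catalysed asymmetric 1,4-addition to one of the two homotopic enone units of the monoketal, in which the chiral Rh–BINAP alkenyl complex selects the enone face and so sets C5, while the excess dienone suppresses double addition.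

Step 3
Reactants: 4 enone
Product: 6 4,4-dimethoxy-6-methyl-5-[3-(4-methoxybenzyloxy)prop-1-en-2-yl]cyclohex-2-en-1-one (epimers at the methyl-bearing carbon), via lithium dienolate 5 (not isolated)
Conditions: LDA (1.1 equiv), THF, −78 °C; MeI, −78 → −40 °C
Reagents that add atoms: methyl iodide, CI
Why: Kinetic α′-deprotonation (the γ-carbon is the ketal carbon and has no hydrogen) gives the cross-conjugated dienolate, which is C-methylated at C10 (enolate alkylation); the epimer ratio is irrelevant because C10 is re-enolised in step 4.

Step 4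
Reactants: 6 methyl enone
Product: 8 4,4-dimethoxy-6-methyl-5-[3-(4-methoxybenzyloxy)prop-1-en-2-yl]-6-vinylcyclohex-2-en-1-one (vinyl trans to the C5 side chain), via lithium enolate 7 (not isolated)
Conditions: LiHMDS (1.3 equiv), THF, −78 → 0 °C; Pd2(dba)3 (2.5 mol %), P(t-Bu)3 (6 mol %), vinyl bromide (1 M in THF, 3 equiv), rt
Reagents that add atoms: vinyl bromide, C=CBr
Why: Palladium-catalysed α-alkenylation of a ketone enolate (oxidative addition of vinyl bromide, enolate transmetalation, C–C reductive elimination), in which the C5 side chain is pseudo-axial next to the tetrasubstituted enolate (A(1,2) strain with the C10 methyl) so that palladium binds C10 on the opposite face and the vinyl group enters trans to the side chain, creating the quaternary centre.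

Step 5
Reactants: 8 vinyl enone ketal
Product: 9 5-methyl-6-[3-(4-methoxybenzyloxy)prop-1-en-2-yl]-5-vinylcyclohex-2-ene-1,4-dione
Conditions: 5% aq. oxalic acid, THF, 0 °C → rt
Reagents that add atoms: water, O
Why: Acid-catalysed ketal hydrolysis, in which the quaternary C10 blocks aromatisation, the cold weakly acidic medium limits enolisation at C5 and the PMB ether survives.

Step 6
Reactants: 9 ene-dione
Product: 10 4-hydroxy-6-methyl-5-[3-(4-methoxybenzyloxy)prop-1-en-2-yl]-6-vinylcyclohex-2-en-1-one (C6 hydroxyl down, cis to the C5 side chain)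
Conditions: (S)-2-methyl-CBS-oxazaborolidine (0.2 equiv), catecholborane (1.5 equiv), toluene, −78 °C; aqueous work-up
Reagents that add atoms: none
Why: Corey–Bakshi–Shibata 1,2-reduction, in which the C6 carbonyl (next to tertiary C5) reacts before the C9 carbonyl (next to quaternary C10) and hydride is delivered to the face opposite the adjacent C5 side chain (substrate bias reinforced by the catalyst, with the branched C5 side as the large group), placing the C6 hydroxyl cis to the side chain.

Step 7
Reactants: 10 hydroxy enone
Product: 11 tert-butyldimethylsilyl ether of 10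
Conditions: TBSOTf (1.3 equiv), 2,6-lutidine (2 equiv), CH2Cl2, −78 → 0 °C
Reagents that add atoms: tert-butyldimethylsilyl triflate, CC(C)(C)[Si](C)(C)OS(=O)(=O)C(F)(F)F
Why: Silylation of the secondary allylic alcohol with a silyl triflate gives the bulky γ-silyloxy group that will steer the next conjugate addition.

Step 8
Reactants: 11 silyloxy enone
Product: 13 4-(tert-butyldimethylsilyloxy)-2-methyl-3-[3-(4-methoxybenzyloxy)prop-1-en-2-yl]-5-[(trimethylsilyl)ethynyl]-2-vinylcyclohexan-1-one (alkynyl up), via trimethylsilyl enol ether 12 (not isolated)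
Conditions: Me3SiC≡CH, n-BuLi, THF, −78 °C; ZnBr2, 0 °C; 11, TMSOTf (1.5 equiv), Et2O/THF, −40 °C; then 1 M HCl, THF, 0 °C
Reagents that add atoms: trimethylsilylacetylene, C#C[Si](C)(C)C; trimethylsilyl triflate, C[Si](C)(C)OS(=O)(=O)C(F)(F)F (its silicon stays only in 12)
Why: Silyl-triflate-promoted conjugate addition of an alkynylzinc reagent to the enone, in which the nucleophile attacks C7 axially on the face opposite both the adjacent C6 silyloxy group and the C5 side chain, so the alkynyl group ends up trans to the C6 oxygen, and dilute acid cleaves the labile enol ether to the ketone.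

Step 9
Reactants: 13 alkynyl ketone
Product: 15 enol triflate of 13 (C8=C9), via potassium enolate 14 (not isolated)
Conditions: KHMDS (1.2 equiv), THF, −78 °C; PhNTf2 (1.3 equiv), −78 → 0 °C
Reagents that add atoms: N-phenylbis(trifluoromethanesulfonimide), O=S(=O)(N(c1ccccc1)S(=O)(=O)C(F)(F)F)C(F)(F)F
Why: The ketone can enolise only towards C8 because C10 is quaternary, so O-sulfonylation of the enolate gives a single enol triflate (enol triflate formation).

Step 10
Reactants: 15 enol triflate
Product: 16 cyclohexene with a C8=C9 double bond (C6 silyl ether, C7 silylalkyne)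
Conditions: Pd(OAc)2 (5 mol %), PPh3 (10 mol %), n-Bu3N (3 equiv), HCO2H (2 equiv), DMF, 60 °C
Reagents that add atoms: none
Why: Palladium-catalysed formate reduction of an enol triflate (oxidative addition, formate exchange, decarboxylation, C–H reductive elimination) should leave the C8=C9 alkene without touching the silylalkyne or the other alkenes.

Step 11
Reactants: 16 silylated cyclohexene
Product: 17 homoallylic alcohol with a terminal alkyne (C6 hydroxyl down, C7 ethynyl up)
Conditions: TBAF (3 equiv), THF, 0 °C → rt
Reagents that add atoms: none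
Why: Fluoride-mediated desilylation removes the C6 silyl ether and the alkynyl silane in one operation, and the PMB ether is unaffected.

Step 12
Reactants: 17 homoallylic alcohol
Product: 18 8,9-epoxy alcohol (oxirane down, cis to the C6 hydroxyl, trans to the C7 ethynyl group)
Conditions: VO(acac)2 (5 mol %), t-BuOOH (1.3 equiv, in decane), CH2Cl2, 0 °C → rt
Reagents that add atoms: tert-butyl hydroperoxide, CC(C)(C)OO
Why: Hydroxyl-directed vanadium-catalysed epoxidation, in which the pseudo-axial homoallylic C6 alkoxide binds vanadium and delivers the peroxide oxygen to the same face of the ring alkene, setting the oxirane cis to the C6 oxygen, while the side-chain alkene is deactivated by its allylic ether oxygen and the vinyl and alkyne groups are out of reach.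

Step 13
Reactants: 18 epoxy alcohol; 19 angelic acid
Product: 20 epoxy alkyne angelate (C6 ester of 18)
Conditions: 19, 2,4,6-trichlorobenzoyl chloride, Et3N, toluene, rt; then 18, 75 °C
Reagents that add atoms: none
Why: Yamaguchi-type esterification through the preformed mixed anhydride, in which omitting a nucleophilic catalyst should preserve the Z geometry of the angelate and the C6 hydroxyl is the only free alcohol.

Step 14
Reactants: 20 epoxy alkyne angelate
Product: 22 cis-fused α-methylene-γ-butyrolactone with a free C9 hydroxyl, via magnesium acrylate 21 (not isolated)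
Conditions: undivided cell, Mg anode, carbon-fibre cathode, Ni(bpy)3(BF4)2 (10 mol %), n-Bu4NBF4 (0.1 M), DMF, CO2 (1 atm), 20 °C, constant current (about 2.2 F/mol); then 50 °C; 1 M HCl work-up
Reagents that add atoms: carbon dioxide, O=C=O
Why: Cathodically generated zerovalent nickel–bipyridine couples the terminal alkyne with CO2 by oxidative cyclisation to an oxanickelacyclopentenone in which the new C11–C12 bond lies at the internal alkyne carbon and nickel at the terminal one; Mg2+ from the anode cleaves the Ni–O bond, and protonation of the alkenyl–nickel bond leaves the exocyclic CH2 and returns divalent nickel to the cathode. The closest known reaction type is the nickel–bipyridine-catalysed electrochemical hydrocarboxylation of terminal alkynes to 2-substituted acrylic acids with a sacrificial magnesium anode, here telescoped with the equally known lactonisation of an epoxy carboxylate (the oxirane analogue of an iodolactonisation). The γ-lactone closes 5-exo-tet: the magnesium carboxylate on C11 attacks C8 of the Mg2+-activated oxirane from the up face, anti to the departing oxygen, and release of oxirane strain drives the O–C8 bond formation. C8 is inverted, so the lactone oxygen ends cis to the C7 substituent (cis ring fusion), and C9 keeps the oxirane oxygen as a free hydroxyl trans to the lactone oxygen; both follow from the oxirane configuration set in step 12, and no other centre is touched. The step needs Markovnikov regiochemistry in the CO2 coupling (secured by the bipyridine ligand, which keeps the ring substituent away from nickel), attack at C8 and not C9 (C9 would need a 6-endo closure at a neopentyl carbon) and chemoselectivity for the alkyne over the vinyl group, the 1,1-disubstituted alkene and the angelate, which should not be reduced at the potential of the divalent/zerovalent nickel couple. A halide-free electrolyte is chosen so that the oxirane is not converted to a cyclic carbonate by CO2 before the carboxylate arrives.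

Step 15
Reactants: 22 hydroxy lactone; 23 (R)-2-methylbutanoic acid
Product: 24 C9 (R)-2-methylbutanoate of 22 (PMB ether of the C15 alcohol)
Conditions: EDC·HCl (2 equiv), DMAP (0.3 equiv), CH2Cl2, 0 °C → rt
Reagents that add atoms: none
Why: Steglich esterification of the only free hydroxyl (C9), in which activation as the O-acylisourea at low temperature should keep the α-stereocentre of the acid intact.

Step 16
Reactants: 24 PMB ether
Product: 25 C15 allylic alcohol
Conditions: DDQ (1.5 equiv), CH2Cl2/pH 7 buffer (10:1), 0 °C
Reagents that add atoms: none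
Why: Oxidative cleavage of the 4-methoxybenzyl ether by benzylic hydride abstraction, to which the esters, the lactone and the alkenes are inert.

Step 17
Reactants: 25 allylic alcohol
Product: 26 CNP0295282.1
Conditions: Dess–Martin periodinane (1.5 equiv), NaHCO3, CH2Cl2, 0 °C → rt
Reagents that add atoms: none
Why: Dess–Martin oxidation of the primary allylic alcohol to the 2-substituted acrolein under buffered, non-basic conditions that should not isomerise the angelate or add to the α-methylene lactone.

Compound list

1 | 4-methoxybenzyl propargyl ether | C#CCOCc1ccc(OC)cc1 | starting material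
2 | 2-[3-(4-methoxybenzyloxy)prop-1-en-2-yl]-4,4,5,5-tetramethyl-1,3,2-dioxaborolane | C=C(COCc1ccc(OC)cc1)B1OC(C)(C)C(C)(C)O1 | intermediate
3 | 4,4-dimethoxycyclohexa-2,5-dien-1-one | COC1(OC)C=CC(=O)C=C1 | starting material
4 | (R)-4,4-dimethoxy-5-[3-(4-methoxybenzyloxy)prop-1-en-2-yl]cyclohex-2-en-1-one (C5 side chain down) | O=C1C=CC(OC)(OC)[C@@H](C(=C)COCc2ccc(OC)cc2)C1 | intermediate
5 | lithium dienolate of 4 (cross-conjugated, C9–O/C10) | [Li+].[O-]C1=C[C@H](C(=C)COCc2ccc(OC)cc2)C(OC)(OC)C=C1 | intermediate
6 | 4,4-dimethoxy-6-methyl-5-[3-(4-methoxybenzyloxy)prop-1-en-2-yl]cyclohex-2-en-1-one, C5 as in 4, mixture of epimers at the methyl-bearing carbon | CC1[C@H](C(=C)COCc2ccc(OC)cc2)C(OC)(OC)C=CC1=O | intermediate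
7 | lithium enolate of 6 (tetrasubstituted at C10) | [Li+].[O-]C1=C(C)[C@H](C(=C)COCc2ccc(OC)cc2)C(OC)(OC)C=C1 | intermediate
8 | 4,4-dimethoxy-6-methyl-5-[3-(4-methoxybenzyloxy)prop-1-en-2-yl]-6-vinylcyclohex-2-en-1-one; vinyl up, methyl and C5 side chain down | C=C[C@@]1(C)[C@H](C(=C)COCc2ccc(OC)cc2)C(OC)(OC)C=CC1=O | intermediate
9 | 5-methyl-6-[3-(4-methoxybenzyloxy)prop-1-en-2-yl]-5-vinylcyclohex-2-ene-1,4-dione; configuration as in 8 | C=C[C@@]1(C)[C@H](C(=C)COCc2ccc(OC)cc2)C(=O)C=CC1=O | intermediate
10 | 4-hydroxy-6-methyl-5-[3-(4-methoxybenzyloxy)prop-1-en-2-yl]-6-vinylcyclohex-2-en-1-one; C6 hydroxyl down, cis to the C5 side chain | C=C[C@@]1(C)[C@H](C(=C)COCc2ccc(OC)cc2)[C@H](O)C=CC1=O | intermediate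
11 | tert-butyldimethylsilyl ether of 10 | C=C[C@@]1(C)[C@H](C(=C)COCc2ccc(OC)cc2)[C@H](O[Si](C)(C)C(C)(C)C)C=CC1=O | intermediate
12 | trimethylsilyl enol ether (C8=C9) of ketone 13 | C=C[C@@]1(C)[C@H](C(=C)COCc2ccc(OC)cc2)[C@H](O[Si](C)(C)C(C)(C)C)[C@@H](C#C[Si](C)(C)C)C=C1O[Si](C)(C)C | intermediate
13 | 4-(tert-butyldimethylsilyloxy)-2-methyl-3-[3-(4-methoxybenzyloxy)prop-1-en-2-yl]-5-[(trimethylsilyl)ethynyl]-2-vinylcyclohexan-1-one; C7 alkynyl up, trans to the C6 silyloxy group and the C5 side chain | C=C[C@@]1(C)[C@H](C(=C)COCc2ccc(OC)cc2)[C@H](O[Si](C)(C)C(C)(C)C)[C@@H](C#C[Si](C)(C)C)CC1=O | intermediate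
14 | potassium enolate of 13 (C8=C9) | C=C[C@@]1(C)[C@H](C(=C)COCc2ccc(OC)cc2)[C@H](O[Si](C)(C)C(C)(C)C)[C@@H](C#C[Si](C)(C)C)C=C1[O-].[K+] | intermediate
15 | enol triflate of 13 (C9–OTf, C8=C9) | C=C[C@@]1(C)[C@H](C(=C)COCc2ccc(OC)cc2)[C@H](O[Si](C)(C)C(C)(C)C)[C@@H](C#C[Si](C)(C)C)C=C1OS(=O)(=O)C(F)(F)F | intermediate
16 | cyclohexene with C8=C9; C10 vinyl up and methyl down, C5 side chain down, C6 OTBS down, C7 (trimethylsilyl)ethynyl up | C=C[C@@]1(C)[C@H](C(=C)COCc2ccc(OC)cc2)[C@H](O[Si](C)(C)C(C)(C)C)[C@@H](C#C[Si](C)(C)C)C=C1 | intermediate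
17 | desilylated cyclohexene: C6 hydroxyl down, C7 ethynyl up, C8=C9 | C=C[C@@]1(C)[C@H](C(=C)COCc2ccc(OC)cc2)[C@H](O)[C@@H](C#C)C=C1 | intermediate
18 | 8,9-epoxy alcohol: oxirane down (cis to C6 OH, trans to C7 ethynyl) | C=C[C@@]1(C)[C@H](C(=C)COCc2ccc(OC)cc2)[C@H](O)[C@@H](C#C)[C@@H]2O[C@@H]21 | intermediate
19 | angelic acid, (Z)-2-methylbut-2-enoic acid | C/C=C(/C)C(=O)O | starting material
20 | C6 angelate of 18 (7-ethynyl-8,9-epoxide) | C=C[C@@]1(C)[C@H](C(=C)COCc2ccc(OC)cc2)[C@H](OC(=O)/C(C)=C\C)[C@@H](C#C)[C@@H]2O[C@@H]21 | intermediate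
21 | magnesium 2-substituted acrylate (tetrafluoroborate counter-ion) formed from 20 and CO2, oxirane intact | C=C[C@@]1(C)[C@H](C(=C)COCc2ccc(OC)cc2)[C@H](OC(=O)/C(C)=C\C)[C@@H](C(=C)C(=O)[O-])[C@@H]2O[C@@H]21.[Mg+2].F[B-](F)(F)F | intermediate
22 | cis-fused 8,12-lactone with exocyclic methylene; lactone O and C11 up, free C9 hydroxyl down, C6 angelate down, C15 PMB ether | C=C[C@@]1(C)[C@H](C(=C)COCc3ccc(OC)cc3)[C@H](OC(=O)/C(C)=C\C)[C@H]2C(=C)C(=O)O[C@H]2[C@@H]1O | intermediate
23 | (R)-2-methylbutanoic acid | CC[C@@H](C)C(=O)O | starting material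
24 | C9 (R)-2-methylbutanoate of 22 | C=C[C@@]1(C)[C@H](C(=C)COCc3ccc(OC)cc3)[C@H](OC(=O)/C(C)=C\C)[C@H]2C(=C)C(=O)O[C@H]2[C@@H]1OC(=O)[C@H](C)CC | intermediate
25 | C15 allylic alcohol (PMB removed) | C=C[C@@]1(C)[C@H](C(=C)CO)[C@H](OC(=O)/C(C)=C\C)[C@H]2C(=C)C(=O)O[C@H]2[C@@H]1OC(=O)[C@H](C)CC | intermediate
26 | CNP0295282.1 | C=C[C@@]1(C)[C@H](C(=C)C=O)[C@H](OC(=O)/C(C)=C\C)[C@H]2C(=C)C(=O)O[C@H]2[C@@H]1OC(=O)[C@H](C)CC | target

Total step count: 17. Longest linear sequence: 17 steps (from 1 through 2; 16 steps counted from dienone 3).

Steps most likely to fail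

1. Step 14 (key step). Low-valent nickel may open the oxirane reductively, or the oxirane may be carboxylated to a carbonate, before the alkyne has coupled with CO2; regiocontrol of the coupling may also erode under current. The fallback sets out from 20 and runs the stoichiometric parent reaction without current or Mg2+: Ni(cod)2 and 2,2′-bipyridine (1 equiv each) under CO2 (1 atm) in THF, 0 °C → rt, should give the oxanickelacycle, which is hydrolysed with cold dilute acid to the epoxy acrylic acid F1. Catalytic camphorsulfonic acid in CH2Cl2 then closes the lactone by anti opening of the oxirane, and the sequence comes back to the route at 22.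

2. Step 12. The C6 hydroxyl is also homoallylic to the side-chain alkene, so directed oxygen transfer to that alkene may compete (poor chemoselectivity).

3. Step 4. β-Hydride elimination from the palladium enolate, Heck-type insertion of the vinylpalladium species into the enone, or slow coupling at the hindered tetrasubstituted enolate may dominate. The fallback sets out from 6 and uses a vinyl cation equivalent without a transition metal. LDA in THF at −78 °C followed by phenyl vinyl sulfoxide gives, by Michael addition anti to the C5 side chain, the 2-(phenylsulfinyl)ethyl ketone F2. Thermal syn-elimination of the sulfoxide (toluene, 110 °C, CaCO3) then gives the vinyl group, and the sequence comes back to the route at 8.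

Further compounds

F1 | step 14 | epoxy 2-substituted acrylic acid (free acid corresponding to 21) | C=C[C@@]1(C)[C@H](C(=C)COCc2ccc(OC)cc2)[C@H](OC(=O)/C(C)=C\C)[C@@H](C(=C)C(=O)O)[C@@H]2O[C@@H]21
F2 | step 4 | 6-[2-(phenylsulfinyl)ethyl] analogue of 8 (sulfinylethyl group up, sulfur epimers) | O=S(CC[C@@]1(C)[C@H](C(=C)COCc2ccc(OC)cc2)C(OC)(OC)C=CC1=O)c1ccccc1
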